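**Retrosynthetic overview**
1. Target ⇐ dehydrative, enantiospecific bromonium‑ion polyene cyclisation of acyclic bromo‑diol 19. Ring A closes last (C5–C6 bond, vicinal quaternary centres, spiro C6), with C3–OH/C4–Br already in place.
2. 19 ⇐ Evans syn bromoacetate aldol on aldehyde 12 (sets C3 and C4), then two MeMgBr (gem‑dimethyl carbinol = latent bromonium).
3. Ring B (tetrasubstituted vinyl bromide) ⇐ enone RCM, reductive enol triflation, Ni‑catalysed OTf→Br; formed second, before ring A.
4. The stereodefined tetrasubstituted alkene ⇐ Birch reduction of an ortho‑disubstituted anisole and ozonolysis of the enol ether; the cleaved ring fixes the geometry that later decides the spiro centre.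
5. Ring order: Birch ring (template, cleaved) → ring B (RCM) → ring A (bromonium cyclisation). No Diels–Alder, no enolate allylation/RCM of the spiro centre.

Assumption: locants are those of (3S,4S,6S)-4,10-dibromo-1,5,5,9-tetramethylspiro[5.5]undeca-1,9-dien-3-ol (the configuration read from the SMILES); 1, 13 and 14 are bought. The route is a proposal and has not been run.

**Route**

Step 1
Reactants: 1 (4-methoxy-2-methylphenyl)acetic acid
Product: 2 2-(4-methoxy-2-methylcyclohexa-1,4-dien-1-yl)acetic acid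
Conditions: Li, NH3(l)/THF, t-BuOH, −78 → −33 °C; NH4Cl; cold pH 5 work-up
Reagents that add atoms: none
Why: Birch reduction; the OMe‑ and alkyl‑bearing carbons stay sp2, so the tetrasubstituted C=C carries CH3 and CH2CO2H cis and the two ring CH2 groups cis, which fixes the alkene geometry used later.

Step 2
Reactants: 2 2-(4-methoxy-2-methylcyclohexa-1,4-dien-1-yl)acetic acid
Product: 4 methyl (3E)-4-(carboxymethyl)-3-methyl-6-oxohex-3-enoate, via methoxy hydroperoxide 3 (not isolated)
Conditions: O3 (1.0 equiv, Sudan III end-point), CH2Cl2/MeOH 4:1, −78 °C; then Me2S, −78 °C → rt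
Reagents that add atoms: ozone, [O-][O+]=O; methanol, CO (stays only in 3)
Why: chemoselective ozonolysis of the enol ether (Birch reduction–ozonolysis, Criegee mechanism with MeOH trapping and Me2S reduction); C(OMe) becomes CO2Me, CH becomes CHO, and the tetrasubstituted alkene keeps its ring‑derived geometry.

Step 3
Reactants: 4 methyl (3E)-4-(carboxymethyl)-3-methyl-6-oxohex-3-enoate
Product: 5 methyl (3E)-4-(carboxymethyl)-3-methylhepta-3,6-dienoate
Conditions: KHMDS (1.0 equiv), THF, −78 °C; Ph3P=CH2 (1.2 equiv, from Ph3PCH3Br/KHMDS), −78 → 0 °C; 1 M HCl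
Reagents that add atoms: methylenetriphenylphosphorane, C=P(c1ccccc1)(c1ccccc1)c1ccccc1
Why: Wittig methylenation of the aldehyde with the acid masked as its potassium salt; fast, cold olefination avoids enolisation of the β,γ‑unsaturated aldehyde.

Step 4
Reactants: 5 methyl (3E)-4-(carboxymethyl)-3-methylhepta-3,6-dienoate
Product: 7 methyl (3E)-3,7-dimethyl-6-oxo-4-(prop-2-en-1-yl)octa-3,7-dienoate, via acid chloride 6 (not isolated)
Conditions: (COCl)2, DMF (cat.), CH2Cl2, 0 °C → rt; then CH2=C(CH3)MgBr, CuI (10 mol%), THF, −78 °C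
Reagents that add atoms: oxalyl chloride, O=C(Cl)C(=O)Cl (Cl stays only in 6); isopropenylmagnesium bromide, C=C(C)[Mg]Br
Why: acid chloride formation then copper‑catalysed Grignard acylation, which at −78 °C is selective for COCl over the methyl ester.

Step 5
Reactants: 7 methyl (3E)-3,7-dimethyl-6-oxo-4-(prop-2-en-1-yl)octa-3,7-dienoate
Product: 8 methyl (3E)-3-(4-methyl-3-oxocyclohex-4-en-1-ylidene)butanoate
Conditions: Grubbs II (5 mol%), CH2Cl2 (5 mM), 40 °C; used directly
Reagents that add atoms: none
Why: ring‑closing metathesis of the allyl and isopropenyl‑ketone alkenes closes ring B as a 2‑methylcyclohex‑2‑enone; the neutral conditions leave the tetrasubstituted exocyclic alkene (inert to Ru) and its geometry untouched.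

Step 6
Reactants: 8 methyl (3E)-3-(4-methyl-3-oxocyclohex-4-en-1-ylidene)butanoate
Product: 10 methyl (3E)-3-[4-methyl-3-(trifluoromethanesulfonyloxy)cyclohex-3-en-1-ylidene]butanoate, via lithium enolate 9 (not isolated)
Conditions: L-Selectride (1.05 equiv), THF, −78 °C; then PhNTf2, −78 → 0 °C
Reagents that add atoms: N-phenylbis(trifluoromethanesulfonimide), O=S(=O)(N(c1ccccc1)S(=O)(=O)C(F)(F)F)C(F)(F)F; L-Selectride, [Li+].CCC(C)[BH-](C(C)CC)C(C)CC (Li stays only in 9)
Why: conjugate hydride reduction gives the regiodefined tetrasubstituted enolate, which is O‑triflated before it can equilibrate (reductive enolate trapping, as with carvone).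

Step 7
Reactants: 10 methyl (3E)-3-[4-methyl-3-(trifluoromethanesulfonyloxy)cyclohex-3-en-1-ylidene]butanoate
Product: 11 methyl (3E)-3-(3-bromo-4-methylcyclohex-3-en-1-ylidene)butanoate
Conditions: Ni(OAc)2·4H2O (10 mol%), cod, Zn (cat.), LiBr (3 equiv), DMA/THF, rt
Reagents that add atoms: lithium bromide, [Li+].[Br-]
Why: nickel‑catalysed enol triflate to alkenyl bromide exchange (oxidative addition, halide exchange, reductive elimination) installs the tetrasubstituted vinyl bromide without moving the alkene.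

Step 8
Reactants: 11 methyl (3E)-3-(3-bromo-4-methylcyclohex-3-en-1-ylidene)butanoate
Product: 12 (3E)-3-(3-bromo-4-methylcyclohex-3-en-1-ylidene)butanal
Conditions: DIBAL-H (1.05 equiv), CH2Cl2, −78 °C; MeOH, Rochelle salt; used crude
Reagents that add atoms: none
Why: partial ester reduction through the aluminium hemiacetal, which is stable at −78 °C and releases the aldehyde only on work‑up.

Step 9
Reactants: 13 (4R)-4-benzyl-1,3-oxazolidin-2-one; 14 bromoacetyl bromide
Product: 15 (4R)-4-benzyl-3-(bromoacetyl)-1,3-oxazolidin-2-one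
Conditions: n-BuLi (1.0 equiv), THF, −78 °C; then 14, −78 → 0 °C
Reagents that add atoms: none
Why: N‑acylation of the lithiated oxazolidinone by the acid bromide (standard Evans imide formation).

Step 10
Reactants: 12 (3E)-3-(3-bromo-4-methylcyclohex-3-en-1-ylidene)butanal; 15 (4R)-4-benzyl-3-(bromoacetyl)-1,3-oxazolidin-2-one
Product: 17 (4R)-4-benzyl-3-[(2R,3S,5E)-2-bromo-5-(3-bromo-4-methylcyclohex-3-en-1-ylidene)-3-hydroxyhexanoyl]-1,3-oxazolidin-2-one, via boron enolate 16 (not isolated)
Conditions: Bu2BOTf, Et3N, CH2Cl2, −78 °C; then 12, −78 → 0 °C; pH 7 buffer/MeOH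
Reagents that add atoms: dibutylboron triflate, CCCCB(CCCC)OS(=O)(=O)C(F)(F)F (boron stays only in 16)
Why: Evans syn aldol of the (Z)‑boron enolate of a bromoacetyl imide through a Zimmerman–Traxler chair; the (R)‑benzyl auxiliary sets (2R,3S), the syn bromohydrin that becomes the trans C3–OH/C4–Br pair of the target.

Step 11
Reactants: 17 (4R)-4-benzyl-3-[(2R,3S,5E)-2-bromo-5-(3-bromo-4-methylcyclohex-3-en-1-ylidene)-3-hydroxyhexanoyl]-1,3-oxazolidin-2-one
Product: 18 methyl (2R,3S,5E)-2-bromo-5-(3-bromo-4-methylcyclohex-3-en-1-ylidene)-3-hydroxyhexanoate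
Conditions: MeOMgBr (from MeMgBr + MeOH), MeOH/CH2Cl2, −10 → 0 °C; NH4Cl
Reagents that add atoms: methoxymagnesium bromide, CO[Mg]Br
Why: magnesium methoxide transesterification removes the auxiliary (recovered) under conditions mild enough to spare the base‑sensitive bromohydrin; no stereocentre is touched.

Step 12
Reactants: 18 methyl (2R,3S,5E)-2-bromo-5-(3-bromo-4-methylcyclohex-3-en-1-ylidene)-3-hydroxyhexanoate
Product: 19 (3R,4S,6E)-3-bromo-6-(3-bromo-4-methylcyclohex-3-en-1-ylidene)-2-methylheptane-2,4-diol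
Conditions: MeMgBr (3.5 equiv), THF, −78 → −20 °C; NH4Cl
Reagents that add atoms: methylmagnesium bromide, C[Mg]Br
Why: double Grignard addition to the ester gives the gem‑dimethyl carbinol; the low temperature keeps the magnesium alkoxide from closing to an epoxide, and both stereocentres are untouched.

Step 13
Reactants: 19 (3R,4S,6E)-3-bromo-6-(3-bromo-4-methylcyclohex-3-en-1-ylidene)-2-methylheptane-2,4-diol
Product: 20 (3S,4S,6S)-4,10-dibromo-1,5,5,9-tetramethylspiro[5.5]undeca-1,9-dien-3-ol
Conditions: TsOH·H2O (10 mol%), HFIP, 0 °C → rt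
Reagents that add atoms: none
Why: acid‑promoted ionisation of the tertiary β‑bromo alcohol with anchimeric assistance gives the enantiopure bromonium ion, which closes by 6‑endo bromonium‑initiated cation–olefin (polyene) cyclisation through a chair (Br and OH equatorial, C–Br anti to the forming C5–C6 bond), so the preset alkene geometry puts C11 cis to Br and sets C6 as S; acid‑equilibrated loss of H‑2 gives the trisubstituted alkene.

**Compound list**
1 | (4-methoxy-2-methylphenyl)acetic acid | COc1ccc(CC(=O)O)c(C)c1 | starting material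
2 | 2-(4-methoxy-2-methylcyclohexa-1,4-dien-1-yl)acetic acid | COC1=CCC(CC(=O)O)=C(C)C1 | intermediate
3 | methyl (3E)-4-(carboxymethyl)-6-hydroperoxy-6-methoxy-3-methylhex-3-enoate (methoxy hydroperoxide) | COC(=O)C/C(C)=C(\CC(OC)OO)CC(=O)O | intermediate (not isolated)
4 | methyl (3E)-4-(carboxymethyl)-3-methyl-6-oxohex-3-enoate | COC(=O)C/C(C)=C(\CC=O)CC(=O)O | intermediate
5 | methyl (3E)-4-(carboxymethyl)-3-methylhepta-3,6-dienoate | COC(=O)C/C(C)=C(\CC=C)CC(=O)O | intermediate
6 | methyl (3E)-4-(2-chloro-2-oxoethyl)-3-methylhepta-3,6-dienoate (acid chloride) | COC(=O)C/C(C)=C(\CC=C)CC(=O)Cl | intermediate (not isolated)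
7 | methyl (3E)-3,7-dimethyl-6-oxo-4-(prop-2-en-1-yl)octa-3,7-dienoate | COC(=O)C/C(C)=C(\CC=C)CC(=O)C(C)=C | intermediate
8 | methyl (3E)-3-(4-methyl-3-oxocyclohex-4-en-1-ylidene)butanoate (ester CH2 cis to the ring CH2 next to CH=) | COC(=O)C/C(C)=C1\CC=C(C)C(=O)C1 | intermediate
9 | lithium 5-[(2E)-4-methoxy-4-oxobutan-2-ylidene]-2-methylcyclohex-1-en-1-olate (lithium enolate) | COC(=O)C/C(C)=C1\CCC(C)=C([O-])C1.[Li+] | intermediate (not isolated)
10 | methyl (3E)-3-[4-methyl-3-(trifluoromethanesulfonyloxy)cyclohex-3-en-1-ylidene]butanoate | COC(=O)C/C(C)=C1\CCC(C)=C(OS(=O)(=O)C(F)(F)F)C1 | intermediate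
11 | methyl (3E)-3-(3-bromo-4-methylcyclohex-3-en-1-ylidene)butanoate | COC(=O)C/C(C)=C1\CCC(C)=C(Br)C1 | intermediate
12 | (3E)-3-(3-bromo-4-methylcyclohex-3-en-1-ylidene)butanal | O=CC/C(C)=C1\CCC(C)=C(Br)C1 | intermediate
13 | (4R)-4-benzyl-1,3-oxazolidin-2-one | O=C1N[C@H](Cc2ccccc2)CO1 | starting material
14 | bromoacetyl bromide | BrCC(=O)Br | starting material
15 | (4R)-4-benzyl-3-(bromoacetyl)-1,3-oxazolidin-2-one | O=C(CBr)N1[C@H](Cc2ccccc2)COC1=O | intermediate
16 | (Z)-O-dibutylboryl enolate of 15 (boron enolate; OB and Br cis) | CCCCB(CCCC)O/C(=C\Br)N1[C@H](Cc2ccccc2)COC1=O | intermediate (not isolated)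
17 | (4R)-4-benzyl-3-[(2R,3S,5E)-2-bromo-5-(3-bromo-4-methylcyclohex-3-en-1-ylidene)-3-hydroxyhexanoyl]-1,3-oxazolidin-2-one | O=C([C@H](Br)[C@@H](O)C/C(C)=C1\CCC(C)=C(Br)C1)N2[C@H](Cc3ccccc3)COC2=O | intermediate
18 | methyl (2R,3S,5E)-2-bromo-5-(3-bromo-4-methylcyclohex-3-en-1-ylidene)-3-hydroxyhexanoate | COC(=O)[C@H](Br)[C@@H](O)C/C(C)=C1\CCC(C)=C(Br)C1 | intermediate
19 | (3R,4S,6E)-3-bromo-6-(3-bromo-4-methylcyclohex-3-en-1-ylidene)-2-methylheptane-2,4-diol | CC(C)(O)[C@H](Br)[C@@H](O)C/C(C)=C1\CCC(C)=C(Br)C1 | intermediate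
20 | (3S,4S,6S)-4,10-dibromo-1,5,5,9-tetramethylspiro[5.5]undeca-1,9-dien-3-ol | CC1=C[C@H](O)[C@@H](Br)C(C)(C)[C@]12CCC(C)=C(Br)C2 | target

**Step count and risks**

Total steps: 13. Longest linear sequence: 12 (steps 1–8 and 10–13, from 1 to 20); step 9 is a one‑step side branch.

The three steps most likely to fail:

Step 13 (key cyclisation). The risks are proton loss to the exocyclic methylene instead of the ring alkene, acid damage to the allylic bromohydrin, acid scrambling of the tetrasubstituted alkene before ring closure, and a boat transition state giving the spiro epimer. The fallback sets out from 19 and moves to neutral, buffered solvolysis with a separate alkene isomerisation. HCl (2 M in Et2O), CH2Cl2, −40 °C converts the tertiary carbinol, with bromine assistance and retention, into (3R,4S,6E)-3-bromo-6-(3-bromo-4-methylcyclohex-3-en-1-ylidene)-2-chloro-2-methylheptan-4-ol F1. Solvolysis of this vicinal bromochloride in HFIP with 2,6-lutidine gives the same bromonium ion without free acid and closes ring A under kinetic control, giving 20 together with (3S,4S,6S)-4,10-dibromo-5,5,9-trimethyl-1-methylidenespiro[5.5]undec-9-en-3-ol F2. Cobalt‑salen/PhSiH3 hydrogen‑atom‑transfer isomerisation then moves the exocyclic alkene of F2 into the ring, so the fallback comes back to the route at 20.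

Step 2 (selective ozonolysis). The tetrasubstituted alkene is also very reactive toward ozone, so over‑oxidation may compete with enol ether cleavage. The fallback sets out from 2 and replaces ozone by a sterically governed two‑stage cleavage. Catalytic OsO4/NMO dihydroxylates only the unhindered enol ether, and loss of methanol gives 2-(5-hydroxy-2-methyl-4-oxocyclohex-1-en-1-yl)acetic acid F3. Pb(OAc)4 in MeOH/benzene cleaves this α‑hydroxy ketone into methyl ester plus aldehyde, and the fallback comes back to the route at 4.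

Step 12 (double Grignard addition to the α‑bromo‑β‑hydroxy ester). The risks are Darzens‑type epoxide closure, enolisation, and bromine–magnesium exchange. The fallback sets out from 17 and builds the carbinol one methyl at a time through less basic intermediates. Me3Al/MeNH(OMe)·HCl transamidates the free aldol adduct to (2R,3S,5E)-2-bromo-5-(3-bromo-4-methylcyclohex-3-en-1-ylidene)-3-hydroxy-N-methoxy-N-methylhexanamide F4. MeMgBr stops at (3R,4S,6E)-3-bromo-6-(3-bromo-4-methylcyclohex-3-en-1-ylidene)-4-hydroxyheptan-2-one F5, and MeMgBr/CeCl3 at −78 °C adds the second methyl; the fallback comes back to the route at 19.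

Further compounds
F1 | step 13 | (3R,4S,6E)-3-bromo-6-(3-bromo-4-methylcyclohex-3-en-1-ylidene)-2-chloro-2-methylheptan-4-ol | CC(C)(Cl)[C@H](Br)[C@@H](O)C/C(C)=C1\CCC(C)=C(Br)C1
F2 | step 13 | (3S,4S,6S)-4,10-dibromo-5,5,9-trimethyl-1-methylidenespiro[5.5]undec-9-en-3-ol | C=C1C[C@H](O)[C@@H](Br)C(C)(C)[C@]12CCC(C)=C(Br)C2
F3 | step 2 | 2-(5-hydroxy-2-methyl-4-oxocyclohex-1-en-1-yl)acetic acid | O=C1CC(C)=C(CC(=O)O)CC1O
F4 | step 12 | (2R,3S,5E)-2-bromo-5-(3-bromo-4-methylcyclohex-3-en-1-ylidene)-3-hydroxy-N-methoxy-N-methylhexanamide | CON(C)C(=O)[C@H](Br)[C@@H](O)C/C(C)=C1\CCC(C)=C(Br)C1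
F5 | step 12 | (3R,4S,6E)-3-bromo-6-(3-bromo-4-methylcyclohex-3-en-1-ylidene)-4-hydroxyheptan-2-one | CC(=O)[C@H](Br)[C@@H](O)C/C(C)=C1\CCC(C)=C(Br)C1
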